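**Retrosynthetic overview**

- The target is reached by cleaving six aryl methyl ethers of stilbene 25, which comes from β-resorcylate ester 23 by loss of the ester carbon.
- The strategy rests on ring A, the 3,5-dihydroxyphenyl ring on the alkene. Its two meta hydroxyls and the alkene-bearing carbon between them are the pattern of a folded tetraketide, so ring A is opened across C2–C7 of a methyl 3,5,7-trioxo ester whose C7 ketone is the cinnamoyl carbonyl on the styryl arm of ring B.
- The trioxo ester is stored as diketo-dioxinone 19, made by Claisen coupling of the dianion of keto-dioxinone 16 with the imidazolide of cinnamic acid 13 (from aldehyde 12).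
- In aldehyde 12 the methine C* is set by chiral phosphoric acid transfer hydrogenation of the ortho-hydroxy triarylethylene 8, assembled from deoxybenzoin 3 and the aryl-metal from dibromide 4.
- Rings B, C and D are bought as arenes; ring A is the only ring formed, and it is formed last.

Key step: step 9

Remark on the chemistry: the (R)-phosphoric acid in step 3 is assumed to give the (S)-methine. If a trial run shows the opposite sense, its (S)-enantiomer is used with no other change. The descriptor is (S) in the target and in every intermediate from 9 on, because ring B outranks ring C throughout. In the names below, Ar stands for 5-[(1S)-2-(3,5-dimethoxyphenyl)-1-(2,4-dimethoxyphenyl)ethyl]-2,4-dimethoxyphenyl.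

**Route**

Step 1
Reactants: 1 3-methoxyphenol; 2 3,5-dimethoxyphenylacetic acid
Product: 3 2-(3,5-dimethoxyphenyl)-1-(2-hydroxy-4-methoxyphenyl)ethan-1-one
Conditions: 1 (1.5 equiv), BF3·OEt2 as solvent, 85 °C; then aq. NaOAc
Reagents that add atoms: none
Why: Friedel–Crafts C-acylation of a phenol by an arylacetic acid in BF3·OEt2, the standard entry to 2-hydroxy-4-methoxydeoxybenzoins; the acyl group enters para to OMe and ortho to OH, where the ketone is held as its boron chelate, and the excess of 1 keeps ring D of the acid from acting as the arene.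

Step 2
Reactants: 3 the deoxybenzoin; 4 1,5-dibromo-2,4-dimethoxybenzene
Product: 8 2-[1-(5-bromo-2,4-dimethoxyphenyl)-2-(3,5-dimethoxyphenyl)ethenyl]-5-methoxyphenol (E/Z mixture), via aryllithium 5 (not isolated), via arylcerium dichloride 6 (not isolated), via tertiary carbinol 7 (not isolated)
Conditions: 4 (2.5 equiv), n-BuLi (2.5 equiv), THF, −78 °C; anhydrous CeCl3 (2.6 equiv), −78 °C; 3, −78 to 0 °C; aq. NH4Cl; then p-TsOH·H2O (5 mol%), toluene, 50 °C
Reagents that add atoms: none
Why: Single bromine–lithium exchange, transmetalation to the weakly basic organocerium and 1,2-addition to the ketone (one equivalent is spent on the phenol OH), then acid-catalysed E1 dehydration of the doubly benzylic carbinol; cerium suppresses enolisation of the deoxybenzoin, and the alkene geometry does not matter for step 3.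

Step 3
Reactants: 8 the ortho-hydroxy triarylethylene
Product: 9 2-[(1S)-1-(5-bromo-2,4-dimethoxyphenyl)-2-(3,5-dimethoxyphenyl)ethyl]-5-methoxyphenol
Conditions: diethyl 2,6-dimethyl-1,4-dihydropyridine-3,5-dicarboxylate (1.5 equiv), (R)-3,3'-bis(2,4,6-triisopropylphenyl)-1,1'-binaphthalene-2,2'-diyl hydrogen phosphate (10 mol%), ClCH2CH2Cl, 25 °C
Reagents that add atoms: none
Why: Chiral phosphoric acid-catalysed asymmetric transfer hydrogenation of an ortho-hydroxyphenyl 1,1-diarylalkene: protonation of the alkene CH gives an ortho-quinone methide hydrogen-bonded to the phosphate (both alkene isomers converge on it), and the Hantzsch ester bound to the same phosphate delivers hydride to one face of the exocyclic carbon, which sets C*.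

Step 4
Reactants: 9 the (S)-phenol
Product: 10 1-bromo-5-[(1S)-2-(3,5-dimethoxyphenyl)-1-(2,4-dimethoxyphenyl)ethyl]-2,4-dimethoxybenzene
Conditions: MeI (3 equiv), K2CO3 (2 equiv), DMF, 25 °C
Reagents that add atoms: iodomethane, CI
Why: Williamson O-methylation of the phenoxide; C* carries no acidic hydrogen under carbonate and is untouched.

Step 5
Reactants: 10 the aryl bromide
Product: 12 5-[(1S)-2-(3,5-dimethoxyphenyl)-1-(2,4-dimethoxyphenyl)ethyl]-2,4-dimethoxybenzaldehyde (Ar–CHO), via aryllithium 11 (not isolated)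
Conditions: n-BuLi (1.1 equiv), THF, −78 °C; DMF (3 equiv), −78 to 0 °C; aq. NH4Cl
Reagents that add atoms: N,N-dimethylformamide, CN(C)C=O
Why: Bromine–lithium exchange followed by Bouveault formylation; at −78 °C the exchange is far faster than deprotonation of the diarylmethine or ortho-lithiation next to the methoxy groups.

Step 6
Reactants: 12 the aldehyde
Product: 13 (E)-3-Ar-prop-2-enoic acid
Conditions: malonic acid (3 equiv), pyridine, piperidine (0.2 equiv), 90 °C
Reagents that add atoms: malonic acid, OC(=O)CC(=O)O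
Why: Knoevenagel–Doebner condensation; decarboxylative elimination from the arylidene malonic acid should give the (E)-cinnamic acid, as is usual for 2,4-dimethoxybenzaldehydes.

Step 7
Reactants: 14 2,2,6-trimethyl-4H-1,3-dioxin-4-one
Product: 16 2,2-dimethyl-6-(2-oxopropyl)-4H-1,3-dioxin-4-one, via lithium dienolate 15 (not isolated)
Conditions: LiN(SiMe3)2 (1.0 equiv), THF, −78 °C; AcCl (0.5 equiv), −78 °C; aq. HCl
Reagents that add atoms: acetyl chloride, CC(Cl)=O
Why: γ-Selective C-acylation of the vinylogous ester dienolate with an acid chloride; half an equivalent of acetyl chloride is used because the more acidic product consumes a second equivalent of dienolate.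

Step 8
Reactants: 13 the cinnamic acid; 16 the keto-dioxinone
Product: 19 6-[(E)-6-Ar-2,4-dioxohex-5-en-1-yl]-2,2-dimethyl-4H-1,3-dioxin-4-one, via acyl imidazolide 17 (not isolated), via dilithium dianion 18 (not isolated)
Conditions: 13, 1,1'-carbonyldiimidazole (1.1 equiv), THF, 25 °C; separately 16 (3 equiv), LiN(i-Pr)2 (6 equiv), THF, −78 °C; combine, −78 to −40 °C; aq. HCl to pH 3
Reagents that add atoms: none
Why: Claisen-type C-acylation of a 1,3-dicarbonyl dianion at its terminal carbon by an acyl imidazolide; the hard terminal carbanion should attack the acyl carbon and not the electron-rich cinnamoyl β-carbon, and the excess dianion absorbs the imidazole N–H and the acidic diketone product.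

Step 9
Reactants: 19 the diketo-dioxinone
Product: 23 methyl 2,4-dihydroxy-6-[(E)-2-Ar-ethenyl]benzoate, via acylketene 20 (not isolated), via triketo ester 21 (not isolated), via cyclic aldol 22 (not isolated)
Conditions: MeOH (10 equiv), toluene, 110 °C, sealed tube; concentrate; Cs2CO3 (2 equiv), MeOH, 20 °C; then HCl in MeOH to pH 2–3, 0 °C, short contact
Reagents that add atoms: methanol, CO
Why: Thermal retro-[4+2] of the dioxinone expels acetone and gives acylketene 20, which the excess methanol should capture faster than any internal enol oxygen, so that the full chain appears as methyl 3,5,7-trioxo ester 21; Cs2CO3 then forms the C2 enolate, which adds to the C7 cinnamoyl ketone to give aldol 22, and acid-assisted loss of water with enolisation of the C3 and C5 carbonyls gives the arene. The closest known reaction type is the biomimetic aldol aromatisation of 3,5,7-triketo esters to β-resorcylates, including its dioxinone-masked acylketene form; the conjugated C7 ketone is the only extension. Ring A closes by a 6-(enolexo)-exo-trig aldol that makes the C2–C7 bond. No stereocentre is formed, C* has no acidic hydrogen and should survive carbonate, and the (E)-alkene is carried through unchanged. The selectivity needed is C2-to-C7 aldol over C6-to-C1 Claisen closure to an acylphloroglucinol, lactonisation to a 4-hydroxy-2-pyranone and oxa-Michael closure to a dihydropyranone; the poorly electrophilic methyl ester terminus with a mild carbonate base favours the aldol mode, and the 2,4-dimethoxyaryl group on C9 lowers the electrophilicity of the enone β-carbon.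

Step 10
Reactants: 23 the methyl β-resorcylate
Product: 25 5-[(E)-2-Ar-ethenyl]benzene-1,3-diol, via resorcylic acid 24 (not isolated)
Conditions: 6 M aq. KOH, MeOH, 120 °C, sealed tube, argon; then aq. NH4Cl to pH 6–7
Reagents that add atoms: none
Why: Saponification followed by protodecarboxylation of the β-resorcylate (ipso-protonation of the electron-rich ring, then loss of CO2), as seen when 6-substituted 2,4-dihydroxybenzoate esters are hydrolysed in hot alkali; staying basic avoids acid-induced lactonisation of the stilbene acid to a dihydroisocoumarin.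

Step 11
Reactants: 25 the hexamethyl ether
Product: 26 4-[(1S)-2-(3,5-dihydroxyphenyl)-1-{5-[(E)-2-(3,5-dihydroxyphenyl)ethenyl]-2,4-dihydroxyphenyl}ethyl]benzene-1,3-diol (target)
Conditions: BBr3 (15 equiv), CH2Cl2, −78 to 0 °C; then MeOH and ice-water
Reagents that add atoms: none
Why: Lewis acid ether cleavage (bromide attacks the methyl group of each aryl ether–BBr3 adduct), the usual final step for polymethoxystilbenes; low temperature and a prompt quench limit acid-promoted reactions of the electron-rich alkene, and C* is not ionisable under these conditions.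

**Compound list**

1 | 3-methoxyphenol | COc1cccc(O)c1 | starting material
2 | 3,5-dimethoxyphenylacetic acid | COc1cc(CC(=O)O)cc(OC)c1 | starting material
3 | 2-(3,5-dimethoxyphenyl)-1-(2-hydroxy-4-methoxyphenyl)ethan-1-one | COc1ccc(C(=O)Cc2cc(OC)cc(OC)c2)c(O)c1 | intermediate
4 | 1,5-dibromo-2,4-dimethoxybenzene | COc1cc(OC)c(Br)cc1Br | starting material
5 | (5-bromo-2,4-dimethoxyphenyl)lithium (not isolated) | [Li]c1cc(Br)c(OC)cc1OC | intermediate
6 | (5-bromo-2,4-dimethoxyphenyl)cerium dichloride (not isolated) | COc1cc(OC)c([Ce](Cl)Cl)cc1Br | intermediate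
7 | racemic 2-[1-(5-bromo-2,4-dimethoxyphenyl)-2-(3,5-dimethoxyphenyl)-1-hydroxyethyl]-5-methoxyphenol (not isolated) | COc1ccc(C(O)(Cc2cc(OC)cc(OC)c2)c2cc(Br)c(OC)cc2OC)c(O)c1 | intermediate
8 | 2-[1-(5-bromo-2,4-dimethoxyphenyl)-2-(3,5-dimethoxyphenyl)ethenyl]-5-methoxyphenol (E/Z mixture) | COc1ccc(C(=Cc2cc(OC)cc(OC)c2)c2cc(Br)c(OC)cc2OC)c(O)c1 | intermediate
9 | 2-[(1S)-1-(5-bromo-2,4-dimethoxyphenyl)-2-(3,5-dimethoxyphenyl)ethyl]-5-methoxyphenol | Brc1cc([C@@H](Cc2cc(OC)cc(OC)c2)c2ccc(OC)cc2O)c(OC)cc1OC | intermediate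
10 | 1-bromo-5-[(1S)-2-(3,5-dimethoxyphenyl)-1-(2,4-dimethoxyphenyl)ethyl]-2,4-dimethoxybenzene | Brc1cc([C@@H](Cc2cc(OC)cc(OC)c2)c2ccc(OC)cc2OC)c(OC)cc1OC | intermediate
11 | Ar–Li, {5-[(1S)-2-(3,5-dimethoxyphenyl)-1-(2,4-dimethoxyphenyl)ethyl]-2,4-dimethoxyphenyl}lithium (not isolated) | [Li]c1cc([C@@H](Cc2cc(OC)cc(OC)c2)c2ccc(OC)cc2OC)c(OC)cc1OC | intermediate
12 | 5-[(1S)-2-(3,5-dimethoxyphenyl)-1-(2,4-dimethoxyphenyl)ethyl]-2,4-dimethoxybenzaldehyde | O=Cc1cc([C@@H](Cc2cc(OC)cc(OC)c2)c2ccc(OC)cc2OC)c(OC)cc1OC | intermediate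
13 | (E)-3-{5-[(1S)-2-(3,5-dimethoxyphenyl)-1-(2,4-dimethoxyphenyl)ethyl]-2,4-dimethoxyphenyl}prop-2-enoic acid | OC(=O)/C=C/c1cc([C@@H](Cc2cc(OC)cc(OC)c2)c2ccc(OC)cc2OC)c(OC)cc1OC | intermediate
14 | 2,2,6-trimethyl-4H-1,3-dioxin-4-one | CC1=CC(=O)OC(C)(C)O1 | starting material
15 | lithium 2,2-dimethyl-6-methylidene-6H-1,3-dioxin-4-olate (not isolated) | C=C1C=C(O[Li])OC(C)(C)O1 | intermediate
16 | 2,2-dimethyl-6-(2-oxopropyl)-4H-1,3-dioxin-4-one | CC(=O)CC1=CC(=O)OC(C)(C)O1 | intermediate
17 | (E)-3-Ar-1-(1H-imidazol-1-yl)prop-2-en-1-one (not isolated) | O=C(/C=C/c1cc([C@@H](Cc2cc(OC)cc(OC)c2)c2ccc(OC)cc2OC)c(OC)cc1OC)n1ccnc1 | intermediate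
18 | dilithium dianion of 16 (not isolated) | C=C(O[Li])C=C1C=C(O[Li])OC(C)(C)O1 | intermediate
19 | 6-[(E)-6-Ar-2,4-dioxohex-5-en-1-yl]-2,2-dimethyl-4H-1,3-dioxin-4-one | CC1(C)OC(=O)C=C(CC(=O)CC(=O)/C=C/c2cc([C@@H](Cc3cc(OC)cc(OC)c3)c3ccc(OC)cc3OC)c(OC)cc2OC)O1 | intermediate
20 | (E)-9-Ar-nona-1,8-diene-1,3,5,7-tetrone, the acylketene (not isolated) | O=C=CC(=O)CC(=O)CC(=O)/C=C/c1cc([C@@H](Cc2cc(OC)cc(OC)c2)c2ccc(OC)cc2OC)c(OC)cc1OC | intermediate
21 | methyl (E)-9-Ar-3,5,7-trioxonon-8-enoate (not isolated) | COC(=O)CC(=O)CC(=O)CC(=O)/C=C/c1cc([C@@H](Cc2cc(OC)cc(OC)c2)c2ccc(OC)cc2OC)c(OC)cc1OC | intermediate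
22 | methyl 2-hydroxy-4,6-dioxo-2-[(E)-2-Ar-ethenyl]cyclohexane-1-carboxylate (not isolated; ring stereocentres undefined) | COC(=O)C1C(=O)CC(=O)CC1(O)/C=C/c1cc([C@@H](Cc2cc(OC)cc(OC)c2)c2ccc(OC)cc2OC)c(OC)cc1OC | intermediate
23 | methyl 2,4-dihydroxy-6-[(E)-2-Ar-ethenyl]benzoate | COC(=O)c1c(O)cc(O)cc1/C=C/c1cc([C@@H](Cc2cc(OC)cc(OC)c2)c2ccc(OC)cc2OC)c(OC)cc1OC | intermediate
24 | 2,4-dihydroxy-6-[(E)-2-Ar-ethenyl]benzoic acid (not isolated) | OC(=O)c1c(O)cc(O)cc1/C=C/c1cc([C@@H](Cc2cc(OC)cc(OC)c2)c2ccc(OC)cc2OC)c(OC)cc1OC | intermediate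
25 | 5-[(E)-2-Ar-ethenyl]benzene-1,3-diol | Oc1cc(O)cc(/C=C/c2cc([C@@H](Cc3cc(OC)cc(OC)c3)c3ccc(OC)cc3OC)c(OC)cc2OC)c1 | intermediate
26 | 4-[(1S)-2-(3,5-dihydroxyphenyl)-1-{5-[(E)-2-(3,5-dihydroxyphenyl)ethenyl]-2,4-dihydroxyphenyl}ethyl]benzene-1,3-diol | Oc1cc(O)cc(/C=C/c2cc([C@@H](Cc3cc(O)cc(O)c3)c3ccc(O)cc3O)c(O)cc2O)c1 | target

**Step count**

Total: 11 steps. Longest linear sequence: 10 steps (steps 1–6 and 8–11; step 7 is the side branch to 16).

**Steps most likely to fail**

1. Step 9. The unmasked chain may close through oxygen instead of through C2: conjugate addition of the C5 enol oxygen to the cinnamoyl β-carbon, or lactonisation onto the ketene or ester. Methanol or methoxide may also add to the enone. Fallback, setting out from aldehyde 12: Horner–Wadsworth–Emmons olefination with diethyl (3,5-dimethoxybenzyl)phosphonate (KOt-Bu, THF, 0 to 25 °C) should give the (E)-stilbene octamethyl ether F1. BBr3 (CH2Cl2, −78 to 0 °C) then cleaves all eight ethers, and the route is rejoined at the target 26.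

2. Step 3. Facial discrimination in the hydride transfer may be poor, because the exocyclic carbon of the quinone methide carries two large groups (an ortho-substituted aryl and a benzyl) and can adopt two geometries. Turnover may also be slow, since the cation is strongly stabilised. Fallback, setting out from 8: ionic hydrogenation (Et3SiH, CF3CO2H, CH2Cl2, 0 °C) gives the racemic phenol F2. Acylation with (1S)-camphanic chloride (Et3N, 4-dimethylaminopyridine, CH2Cl2) gives the diastereomeric camphanates, the (S)-methine ester F3 and the (R)-methine ester F4, which are separated by crystallisation or chromatography; the bromine atom allows the configuration to be assigned by X-ray diffraction. LiOH in THF/H2O frees the phenol from F3, and the route is rejoined at 9.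

3. Step 8. The dianion may add in conjugate fashion to the cinnamoyl acceptor or be acylated on oxygen, and proton transfer from imidazole or from the product may stop conversion. Fallback, setting out from aldehyde 12: Wittig olefination with (triphenylphosphoranylidene)acetaldehyde (toluene, 80 °C) gives the (E)-enal F5. Dianion 18 (from 16, LiN(i-Pr)2, THF, −78 °C) adds 1,2 to it to give the β-hydroxy ketone F6, whose carbinol configuration is immaterial. Dess–Martin periodinane (CH2Cl2, 0 °C) oxidises the allylic carbinol, and the route is rejoined at 19.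

**Further compounds**

F1 | step 9 | 1-[(1S)-2-(3,5-dimethoxyphenyl)-1-(2,4-dimethoxyphenyl)ethyl]-5-[(E)-2-(3,5-dimethoxyphenyl)ethenyl]-2,4-dimethoxybenzene | COc1cc(OC)cc(/C=C/c2cc([C@@H](Cc3cc(OC)cc(OC)c3)c3ccc(OC)cc3OC)c(OC)cc2OC)c1
F2 | step 3 | racemic 2-[1-(5-bromo-2,4-dimethoxyphenyl)-2-(3,5-dimethoxyphenyl)ethyl]-5-methoxyphenol | Brc1cc(C(Cc2cc(OC)cc(OC)c2)c2ccc(OC)cc2O)c(OC)cc1OC
F3 | step 3 | (1S)-camphanate ester of the (S)-phenol 9 | Brc1cc([C@@H](Cc2cc(OC)cc(OC)c2)c2ccc(OC)cc2OC(=O)[C@@]23CC[C@@](C)(C(=O)O2)C3(C)C)c(OC)cc1OC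
F4 | step 3 | (1S)-camphanate ester of the (R)-phenol | Brc1cc([C@H](Cc2cc(OC)cc(OC)c2)c2ccc(OC)cc2OC(=O)[C@@]23CC[C@@](C)(C(=O)O2)C3(C)C)c(OC)cc1OC
F5 | step 8 | (E)-3-Ar-prop-2-enal | O=C/C=C/c1cc([C@@H](Cc2cc(OC)cc(OC)c2)c2ccc(OC)cc2OC)c(OC)cc1OC
F6 | step 8 | 6-[(E)-6-Ar-4-hydroxy-2-oxohex-5-en-1-yl]-2,2-dimethyl-4H-1,3-dioxin-4-one | CC1(C)OC(=O)C=C(CC(=O)CC(O)/C=C/c2cc([C@@H](Cc3cc(OC)cc(OC)c3)c3ccc(OC)cc3OC)c(OC)cc2OC)O1
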